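**Plan**

- Retrosynthesis: ring D is opened last at C8–C15. Before that, C17 is cut from C16, ring C at C13–C14 and C9–C11, and the spiro δ-lactone at C9–C10 and O–C7, which leaves a ring A epoxide.
- Enabling feature (ent-kaurane numbering): C8 is the α-carbon of the lactone (C7, O, C20, C10, C9, C8). C15 is the free terminus of the C15–C16–C17 allyl unit on C13. Both are nucleophilic and lie 1,3 to each other across ring C (C8, C9, C11, C12, C13, C14), so removing two electrons joins them and closes ring D (C8, C14, C13, C16, C15).
- Forward order: ring A from 4,4-dimethylcyclohexane-1,3-dione, then the spiro-lactone by radical epoxide opening and acrylate addition, then ring C by cuprate addition at C9 and Michael closure C13–C14, then the allylsilane, anodic closure of ring D, and finally the C1 acetate, C15 hydroxyl and C6 aldehyde.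
- Stereochemistry: C5 comes from a catalytic asymmetric conjugate reduction. C1 (Luche reduction), C10 (radical addition) and C9 (cuprate addition) are relayed from C5. C13 is set under equilibrating conditions, C8 is dictated by C13 in the ring D closure, and C15 by Luche reduction of the enone from its open face.

Key step: step 19

Remark: α on ring A means the face of C20. The C8 configuration drawn for 19, 20, 26, 27, 31–33 and 35 and the epoxide configuration of 15 are the expected major ones; both centres become planar later, so they do not matter.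
Remark: the ligand antipode in step 4 is chosen by analogy with simpler 3-substituted cyclohexenones and is exchanged if the sense of induction proves opposite.

Step 1
Reactants: 1 4,4-dimethylcyclohexane-1,3-dione
Product: 2 3-ethoxy-6,6-dimethylcyclohex-2-en-1-one
Conditions: EtOH, p-TsOH (cat.), toluene, reflux, Dean–Stark
Reagents that add atoms: ethanol, CCO
Why: Acid-catalysed enol etherification of the 1,3-dione is reversible and should settle on the vinylogous ester whose ethoxy group sits at the carbonyl remote from the gem-dimethyl group, leaving the hindered carbonyl free for step 2.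

Step 2
Reactants: 2 3-ethoxy-6,6-dimethylcyclohex-2-en-1-one; 3 1,3-dithiane
Product: 6 3-(1,3-dithian-2-yl)-4,4-dimethylcyclohex-2-en-1-one, via 2-lithio-1,3-dithiane 4 (not isolated), via lithium alkoxide adduct 5 (not isolated)
Conditions: 3, n-BuLi, THF, −30 °C; then 2, −78 → 0 °C; then 2 M HCl, THF, rt
Reagents that add atoms: water, O
Why: In this Stork–Danheiser sequence the lithiated dithiane adds 1,2 to the only free carbonyl (which has no α-hydrogen on the gem-dimethyl side), and acid hydrolysis of the enol ether with loss of water transposes the enone so that the masked formyl carbon C6 sits on C5.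

Step 3
Reactants: 6 3-(1,3-dithian-2-yl)-4,4-dimethylcyclohex-2-en-1-one
Product: 7 3-(dimethoxymethyl)-4,4-dimethylcyclohex-2-en-1-one
Conditions: PhI(OCOCF3)2, MeOH, 0 °C → rt
Reagents that add atoms: methanol, CO
Why: Oxidative dethioacetalisation with the hypervalent iodine reagent in methanol is a known direct exchange of a 1,3-dithiane for a dimethyl acetal and should spare the enone.

Step 4
Reactants: 7 3-(dimethoxymethyl)-4,4-dimethylcyclohex-2-en-1-one; 8 N,N-dimethylmethyleneiminium iodide (Eschenmoser's salt)
Product: 10 (2R,3S)-3-(dimethoxymethyl)-2-[(dimethylamino)methyl]-4,4-dimethylcyclohexan-1-one, via diphenylsilyl enol ether 9 (not isolated)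
Conditions: CuCl (5 mol%), NaOt-Bu (5 mol%), (R)-p-Tol-BINAP (5 mol%), Ph2SiH2, toluene, 0 °C; then 8, CH2Cl2, 0 °C → rt
Reagents that add atoms: none
Why: Ligand-controlled copper hydride conjugate reduction of a 3-substituted cyclohexenone delivers hydride to C5 and sets that stereocentre under catalyst control, and the regiodefined silyl enol ether then undergoes a Mannich reaction at C10 anti to the C5 substituent (this second centre is removed in step 5).

Step 5
Reactants: 10 (2R,3S)-3-(dimethoxymethyl)-2-[(dimethylamino)methyl]-4,4-dimethylcyclohexan-1-one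
Product: 12 (3R)-3-(dimethoxymethyl)-4,4-dimethyl-2-methylidenecyclohexan-1-one, via trimethylammonium iodide 11 (not isolated)
Conditions: MeI, CH2Cl2, rt; then sat. aq. NaHCO3, rt; used at once
Reagents that add atoms: none
Why: Quaternisation and bicarbonate-induced E1cB loss of trimethylamine is the standard α-methylenation of ketones, and the mild base should not move the double bond into the ring, so C5 is kept.

Step 6
Reactants: 12 (3R)-3-(dimethoxymethyl)-4,4-dimethyl-2-methylidenecyclohexan-1-one
Product: 13 (1S,3R)-3-(dimethoxymethyl)-4,4-dimethyl-2-methylidenecyclohexan-1-ol (hydroxyl cis to the dimethoxymethyl group)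
Conditions: NaBH4, CeCl3·7H2O, MeOH, −78 °C
Reagents that add atoms: none
Why: In this Luche 1,2-reduction hydride should enter C1 on the side not screened by the C5 substituent, which in either chair gives the alcohol cis to that substituent (both equatorial), i.e. the 1α configuration.

Step 7
Reactants: 13 (1S,3R)-3-(dimethoxymethyl)-4,4-dimethyl-2-methylidenecyclohexan-1-ol
Product: 14 tert-butyl{[(1S,3R)-3-(dimethoxymethyl)-4,4-dimethyl-2-methylidenecyclohexyl]oxy}dimethylsilane
Conditions: t-BuMe2SiCl, imidazole, DMAP (cat.), DMF, 40 °C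
Reagents that add atoms: tert-butyldimethylsilyl chloride, CC(C)(C)[Si](C)(C)Cl
Why: Routine silylation protects O1 for the base and radical steps, and it keeps that oxygen from competing with O20 for the ester in step 9.

Step 8
Reactants: 14 tert-butyl{[(1S,3R)-3-(dimethoxymethyl)-4,4-dimethyl-2-methylidenecyclohexyl]oxy}dimethylsilane
Product: 15 spiro-epoxide of 14 (C10–C20 oxirane; oxygen anti to the C1 and C5 substituents)
Conditions: mCPBA, NaHCO3, CH2Cl2, 0 °C
Reagents that add atoms: 3-chloroperoxybenzoic acid, OOC(=O)c1cccc(Cl)c1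
Why: Prilezhaev epoxidation of the 1,1-disubstituted alkene under buffered conditions leaves the acetal and silyl ether alone, and either epoxide epimer leads to the same C10 radical.

Step 9
Reactants: 15 spiro-epoxide of 14; 16 2,2,2-trifluoroethyl acrylate
Product: 18 saturated spiro δ-lactone (C7(=O)–O–C20–C10–C9H2–C8H2; 1α-OTBS; 6-dimethyl acetal; C20 cis to both ring A substituents), via hydroxy trifluoroethyl ester 17 (not isolated)
Conditions: Cp2TiCl2 (0.3 equiv), Zn dust, 2,4,6-collidine·HCl, 16 (3 equiv), THF, rt → 40 °C
Reagents that add atoms: none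
Why: Nugent–RajanBabu opening of the epoxide by Cp2TiCl gives the tertiary C10 radical, which adds to the acrylate (Giese addition) from the face opposite the 1-silyloxy group, the 5-dimethoxymethyl group and the axial C4 methyl, fixing C10; the C20 hydroxyl then lactonises onto the activated ester.

Step 10
Reactants: 18 saturated spiro δ-lactone
Product: 21 spiro-pentenolide (C8=C9 unsaturated lactone; ring A as in 18), via α-phenylselanyl lactone 19 (not isolated), via selenoxide 20 (not isolated)
Conditions: LiN(i-Pr)2, THF, −78 °C; PhSeBr; then pyridine, 30% H2O2, 0 °C → rt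
Reagents that add atoms: none
Why: α-Selenenylation of the lactone enolate followed by oxidation and selenoxide syn-elimination can only use the C9 hydrogens and so gives the conjugated lactone.

Step 11
Reactants: 22 5-bromopentan-2-one
Product: 23 5-bromo-2-methylpent-1-ene
Conditions: Ph3PCH3Br, NaN(SiMe3)2, THF, 0 °C; then 22, −78 °C → rt
Reagents that add atoms: methyltriphenylphosphonium bromide, C[P+](c1ccccc1)(c1ccccc1)c1ccccc1.[Br-]
Why: Wittig methylenation with a preformed, base-free ylide masks the ketone as a 1,1-disubstituted alkene that tolerates Grignard formation and is unmasked by ozone in step 14.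

Step 12
Reactants: 21 spiro-pentenolide; 23 5-bromo-2-methylpent-1-ene; 8 N,N-dimethylmethyleneiminium iodide
Product: 26 9-(4-methylpent-4-en-1-yl)-8-[(dimethylamino)methyl] lactone (C11 cis to C1 on the lactone ring; C8 substituent trans to the chain), via Grignard reagent 24 (not isolated), via trimethylsilyl ketene acetal 25 (not isolated)
Conditions: 23, Mg, THF; then CuBr·SMe2 (0.2 equiv), Me3SiCl, DMPU, 21, THF, −78 → −30 °C; then 8, CH2Cl2, −30 °C → rt
Reagents that add atoms: none
Why: Copper-catalysed, Me3SiCl-accelerated conjugate addition of the Grignard reagent should reach C9 from the lactone face flanked only by the C1 oxygen (whose silyl group points away), because the other face is covered by a methoxy group of the C6 acetal; this sets C9, and the silyl ketene acetal is then aminomethylated at C8 (Mannich reaction).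

Step 13
Reactants: 26 9-(4-methylpent-4-en-1-yl)-8-[(dimethylamino)methyl] lactone
Product: 28 α-methylene lactone (C8=C14H2) carrying the 4-methylpent-4-en-1-yl chain on C9, via trimethylammonium iodide 27 (not isolated)
Conditions: MeI, CH2Cl2/MeOH, rt; then sat. aq. NaHCO3, rt
Reagents that add atoms: none
Why: Quaternisation and E1cB elimination of trimethylamine is the standard α-methylenation of lactones and introduces C14.

Step 14
Reactants: 28 α-methylene lactone
Product: 30 9-(4-oxopentyl) α-methylene lactone (methyl ketone), via ozonide 29 (not isolated)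
Conditions: O3, CH2Cl2, −78 °C, Sudan Red 7B end point; then PPh3, −78 °C → rt
Reagents that add atoms: ozone, [O-][O+]=O
Why: Ozonolysis is much faster at the electron-rich 1,1-disubstituted alkene than at the electron-poor α-methylene lactone, so titration to the indicator end point should release the methyl ketone selectively.

Step 15
Reactants: 30 9-(4-oxopentyl) α-methylene lactone
Product: 31 tricyclic lactone with ring C closed and an acetyl group on C13 (acetyl equatorial and trans to C10 across ring C; lactone trans-fused)
Conditions: KOt-Bu (0.2 equiv), THF/t-BuOH, 0 °C → rt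
Reagents that add atoms: none
Why: Base-catalysed intramolecular Michael addition (6-exo-trig) of the ketone α-carbon C13 to the α-methylene lactone forms C13–C14, and because C13 and C8 equilibrate the acetyl group should end up equatorial, trans to C10, which is the configuration ring D needs.

Step 16
Reactants: 31 tricyclic 13-acetyl lactone
Product: 33 enol triflate of 31 (C16(OSO2CF3)=CH2 on C13), via potassium enolate 32 (not isolated)
Conditions: KN(SiMe3)2, THF, −78 °C; PhNTf2, −78 → 0 °C
Reagents that add atoms: N-phenylbis(trifluoromethanesulfonimide), O=S(=O)(N(c1ccccc1)S(=O)(=O)C(F)(F)F)C(F)(F)F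
Why: Kinetic deprotonation takes the acetyl methyl group, which is more acidic and more accessible than the C13 methine or the lactone α-hydrogen, and O-triflation gives the terminal enol triflate without disturbing C13.

Step 17
Reactants: 33 enol triflate; 34 (trimethylsilyl)methylmagnesium chloride
Product: 35 tricyclic lactone with a 3-(trimethylsilyl)prop-1-en-2-yl group on C13
Conditions: Pd(PPh3)4 (5 mol%), LiCl, THF, 0 °C → rt
Reagents that add atoms: none
Why: Palladium-catalysed Kumada coupling of enol triflates with Me3SiCH2MgCl is the standard route to 2-substituted allylsilanes, and this Grignard reagent adds only slowly to lactones.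

Step 18
Reactants: 35 allylsilane lactone
Product: 37 tert-butyldimethylsilyl ketene acetal of 35 (C8=C7(OSiMe2t-Bu)–O), via potassium lactone enolate 36 (not isolated)
Conditions: KN(SiMe3)2, THF/DMPU, −78 °C; t-BuMe2SiCl, −78 → 0 °C; non-aqueous work-up, used crude
Reagents that add atoms: tert-butyldimethylsilyl chloride, CC(C)(C)[Si](C)(C)Cl
Why: Deprotonation at C8, the only acidic position left, and O-silylation of the lactone enolate give the tetrasubstituted silyl ketene acetal and erase the C8 configuration.

Step 19
Reactants: 37 silyl ketene acetal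
Product: 38 tetracyclic lactone with ring D closed (C15 methylene; C16 exocyclic methylene; 1α-OTBS; 6-dimethyl acetal)
Conditions: reticulated vitreous carbon anode, Pt cathode, undivided cell, constant current (about 8 mA, 2.2 F/mol), LiClO4 (0.1 M), 2,6-lutidine, CH2Cl2/MeOH 4:1, 0 °C → rt
Reagents that add atoms: none
Why: Proposed new method: one-electron oxidation at the carbon anode should occur at the tetrasubstituted silyl ketene acetal, the most electron-rich group present, giving a radical cation electrophilic at C8; C15, the nucleophilic terminus of the allylsilane on C13, adds to C8, a second electron is lost, and methanol takes Me3Si from the β-silyl cation at C16 and t-BuMe2Si from the lactone oxygen, leaving the C16 methylene and the lactone. The closest known reaction types are the anodic couplings of enol ether and ketene acetal radical cations with allylsilanes and the Pd(OAc)2-mediated cyclisation of silyl enol ethers and lactone silyl ketene acetals onto alkenes to give bicyclo[3.2.1]octanes; joining a lactone ketene acetal and an allylsilane across a ring in this way has not been shown. Ring D closes in the 5-endo mode at the allylsilane alkene, a cation–olefin type closure between the 1,3-diaxial positions C8 and C13 of a chair ring C. The one new stereocentre, C8, is controlled by C13, because the two-carbon bridge can reach C8 only on the face of ring C that carries the C13 side chain, the face of H-9. The step needs oxidation of the ketene acetal before the allylsilane, silyl ether and acetal, and C–C bond formation before solvolysis of the radical cation; the lower oxidation potential of the ketene acetal, the 2,6-lutidine buffer and the short tether to C15 should secure this.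

Step 20
Reactants: 38 tetracyclic lactone
Product: 40 1α-acetate of the tetracyclic lactone (6-dimethyl acetal), via C1 alcohol 39 (not isolated)
Conditions: Bu4NF, AcOH (1 equiv), THF, 0 → 40 °C; then Ac2O, pyridine, DMAP (cat.), rt
Reagents that add atoms: acetic anhydride, CC(=O)OC(C)=O
Why: Fluoride cleavage of the silyl ether is buffered so that the free 1-hydroxyl, which lies over the lactone carbonyl, stays protonated and cannot translactonise, and acetylation in the same flask installs the C1 acetate.

Step 21
Reactants: 40 1α-acetate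
Product: 41 15-hydroxy derivative of 40 (hydroxyl on the side of C14; the 15-epimer of 43)
Conditions: SeO2 (0.5 equiv), t-BuOOH, CH2Cl2, 0 °C → rt
Reagents that add atoms: tert-butyl hydroperoxide (its oxygen reaches C15 through SeO2), CC(C)(C)OO
Why: Allylic oxidation with SeO2 (ene reaction, then [2,3]-sigmatropic shift) can only occur at C15, since the other allylic position is the bridgehead C13, and oxygen is expected on the exposed face toward C14; any enone formed directly joins the route at step 23.

Step 22
Reactants: 41 15-hydroxy derivative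
Product: 42 15-oxo-16-methylene enone (1α-OAc; 6-dimethyl acetal)
Conditions: Dess–Martin periodinane, NaHCO3, CH2Cl2, rt
Reagents that add atoms: none
Why: Dess–Martin oxidation of the allylic alcohol under buffered conditions gives the enone without touching acetal, acetate or lactone.

Step 23
Reactants: 42 enone
Product: 43 15-alcohol with the hydroxyl syn to C9 as in the target (6-dimethyl acetal)
Conditions: NaBH4, CeCl3·7H2O, MeOH, −78 → −40 °C
Reagents that add atoms: none
Why: In this Luche 1,2-reduction the carbonyl face toward C9 is screened by the axial hydrogen on C11, so hydride should enter from the side of C14 and place the hydroxyl syn to C9, while acetate, lactone and acetal are not reduced.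

Step 24
Reactants: 43 15-alcohol
Product: 44 CNP0117386.1
Conditions: p-TsOH·H2O (cat.), acetone/H2O 10:1, rt
Reagents that add atoms: water, O
Why: Mild acid-catalysed hydrolysis (transacetalisation to acetone) of the dimethyl acetal frees the C6 aldehyde under conditions that the acetate, lactone and allylic alcohol should survive.

**Compound list**

1 | 4,4-dimethylcyclohexane-1,3-dione | CC1(C)CCC(=O)CC1=O | starting material
2 | 3-ethoxy-6,6-dimethylcyclohex-2-en-1-one | CCOC1=CC(=O)C(C)(C)CC1 | intermediate
3 | 1,3-dithiane | C1CSCSC1 | starting material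
4 | 2-lithio-1,3-dithiane | [Li]C1SCCCS1 | intermediate
5 | lithium 1-(1,3-dithian-2-yl)-3-ethoxy-6,6-dimethylcyclohex-2-en-1-olate | CCOC1=CC([O-])(C2SCCCS2)C(C)(C)CC1.[Li+] | intermediate
6 | 3-(1,3-dithian-2-yl)-4,4-dimethylcyclohex-2-en-1-one | CC1(C)CCC(=O)C=C1C1SCCCS1 | intermediate
7 | 3-(dimethoxymethyl)-4,4-dimethylcyclohex-2-en-1-one | COC(OC)C1=CC(=O)CCC1(C)C | intermediate
8 | N,N-dimethylmethyleneiminium iodide (Eschenmoser's salt) | C=[N+](C)C.[I-] | starting material
9 | {[(3S)-3-(dimethoxymethyl)-4,4-dimethylcyclohex-1-en-1-yl]oxy}diphenylsilane | COC(OC)[C@H]1C=C(O[SiH](c2ccccc2)c2ccccc2)CCC1(C)C | intermediate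
10 | (2R,3S)-3-(dimethoxymethyl)-2-[(dimethylamino)methyl]-4,4-dimethylcyclohexan-1-one | CN(C)C[C@@H]1C(=O)CCC(C)(C)[C@H]1C(OC)OC | intermediate
11 | N-methyl ammonium iodide of 10 | C[N+](C)(C)C[C@@H]1C(=O)CCC(C)(C)[C@H]1C(OC)OC.[I-] | intermediate
12 | (3R)-3-(dimethoxymethyl)-4,4-dimethyl-2-methylidenecyclohexan-1-one | C=C1C(=O)CCC(C)(C)[C@H]1C(OC)OC | intermediate
13 | (1S,3R)-3-(dimethoxymethyl)-4,4-dimethyl-2-methylidenecyclohexan-1-ol | C=C1[C@@H](O)CCC(C)(C)[C@H]1C(OC)OC | intermediate
14 | tert-butyldimethylsilyl ether of 13 | C=C1[C@@H](O[Si](C)(C)C(C)(C)C)CCC(C)(C)[C@H]1C(OC)OC | intermediate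
15 | spiro-epoxide of 14 (oxygen anti to the C1 and C5 substituents) | C1O[C@@]12[C@@H](O[Si](C)(C)C(C)(C)C)CCC(C)(C)[C@H]2C(OC)OC | intermediate
16 | 2,2,2-trifluoroethyl acrylate | C=CC(=O)OCC(F)(F)F | starting material
17 | 2,2,2-trifluoroethyl 3-(ring A)-propanoate with free C20 hydroxymethyl on C10 | OC[C@@]1(CCC(=O)OCC(F)(F)F)[C@@H](O[Si](C)(C)C(C)(C)C)CCC(C)(C)[C@H]1C(OC)OC | intermediate
18 | saturated spiro δ-lactone (1α-OTBS; 6-dimethyl acetal) | O=C1OC[C@@]2(CC1)[C@@H](O[Si](C)(C)C(C)(C)C)CCC(C)(C)[C@H]2C(OC)OC | intermediate
19 | 8-phenylselanyl derivative of 18 (C8 epimers) | O=C1OC[C@@]2(CC1[Se]c1ccccc1)[C@@H](O[Si](C)(C)C(C)(C)C)CCC(C)(C)[C@H]2C(OC)OC | intermediate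
20 | selenoxide of 19 | O=C1OC[C@@]2(CC1[Se](=O)c1ccccc1)[C@@H](O[Si](C)(C)C(C)(C)C)CCC(C)(C)[C@H]2C(OC)OC | intermediate
21 | spiro-pentenolide (C8=C9) | O=C1OC[C@@]2(C=C1)[C@@H](O[Si](C)(C)C(C)(C)C)CCC(C)(C)[C@H]2C(OC)OC | intermediate
22 | 5-bromopentan-2-one | CC(=O)CCCBr | starting material
23 | 5-bromo-2-methylpent-1-ene | C=C(C)CCCBr | intermediate
24 | (4-methylpent-4-en-1-yl)magnesium bromide | C=C(C)CCC[Mg]Br | intermediate
25 | trimethylsilyl ketene acetal of the C9 adduct | C=C(C)CCC[C@@H]1C=C(O[Si](C)(C)C)OC[C@]12[C@@H](O[Si](C)(C)C(C)(C)C)CCC(C)(C)[C@H]2C(OC)OC | intermediate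
26 | 9-(4-methylpent-4-en-1-yl)-8-[(dimethylamino)methyl] lactone (8,9-trans) | C=C(C)CCC[C@@H]1[C@@H](CN(C)C)C(=O)OC[C@]12[C@@H](O[Si](C)(C)C(C)(C)C)CCC(C)(C)[C@H]2C(OC)OC | intermediate
27 | N-methyl ammonium iodide of 26 | C=C(C)CCC[C@@H]1[C@@H](C[N+](C)(C)C)C(=O)OC[C@]12[C@@H](O[Si](C)(C)C(C)(C)C)CCC(C)(C)[C@H]2C(OC)OC.[I-] | intermediate
28 | α-methylene lactone with the 4-methylpent-4-en-1-yl chain on C9 | C=C(C)CCC[C@@H]1C(=C)C(=O)OC[C@]12[C@@H](O[Si](C)(C)C(C)(C)C)CCC(C)(C)[C@H]2C(OC)OC | intermediate
29 | ozonide (1,2,4-trioxolane) of the side-chain alkene of 28 | CC1(OCOO1)CCC[C@@H]2C(=C)C(=O)OC[C@]23[C@@H](O[Si](C)(C)C(C)(C)C)CCC(C)(C)[C@H]3C(OC)OC | intermediate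
30 | 9-(4-oxopentyl) α-methylene lactone | CC(=O)CCC[C@@H]1C(=C)C(=O)OC[C@]12[C@@H](O[Si](C)(C)C(C)(C)C)CCC(C)(C)[C@H]2C(OC)OC | intermediate
31 | tricyclic lactone with 13-acetyl group (acetyl trans to C10; lactone trans-fused) | CC(=O)[C@@H]1CC[C@@H]2[C@@H](C1)C(=O)OC[C@]23[C@@H](O[Si](C)(C)C(C)(C)C)CCC(C)(C)[C@H]3C(OC)OC | intermediate
32 | potassium enolate of 31 at the acetyl methyl group | C=C([O-])[C@@H]1CC[C@@H]2[C@@H](C1)C(=O)OC[C@]23[C@@H](O[Si](C)(C)C(C)(C)C)CCC(C)(C)[C@H]3C(OC)OC.[K+] | intermediate
33 | enol triflate of 31 | C=C(OS(=O)(=O)C(F)(F)F)[C@@H]1CC[C@@H]2[C@@H](C1)C(=O)OC[C@]23[C@@H](O[Si](C)(C)C(C)(C)C)CCC(C)(C)[C@H]3C(OC)OC | intermediate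
34 | (trimethylsilyl)methylmagnesium chloride | C[Si](C)(C)C[Mg]Cl | starting material
35 | tricyclic lactone with 3-(trimethylsilyl)prop-1-en-2-yl group on C13 | C=C(C[Si](C)(C)C)[C@@H]1CC[C@@H]2[C@@H](C1)C(=O)OC[C@]23[C@@H](O[Si](C)(C)C(C)(C)C)CCC(C)(C)[C@H]3C(OC)OC | intermediate
36 | potassium enolate of lactone 35 | C=C(C[Si](C)(C)C)[C@@H]1CC[C@@H]2C(C1)=C([O-])OC[C@]23[C@@H](O[Si](C)(C)C(C)(C)C)CCC(C)(C)[C@H]3C(OC)OC.[K+] | intermediate
37 | tert-butyldimethylsilyl ketene acetal of 35 | C=C(C[Si](C)(C)C)[C@@H]1CC[C@@H]2C(C1)=C(O[Si](C)(C)C(C)(C)C)OC[C@]23[C@@H](O[Si](C)(C)C(C)(C)C)CCC(C)(C)[C@H]3C(OC)OC | intermediate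
38 | tetracyclic lactone (ring D closed; C16 methylene; 1α-OTBS; 6-dimethyl acetal) | C=C1[C@@H]2CC[C@@H]3[C@](C2)(C(=O)OC[C@]32[C@@H](O[Si](C)(C)C(C)(C)C)CCC(C)(C)[C@H]2C(OC)OC)C1 | intermediate
39 | 1α-alcohol from 38 | C=C1[C@@H]2CC[C@@H]3[C@](C2)(C(=O)OC[C@]32[C@@H](O)CCC(C)(C)[C@H]2C(OC)OC)C1 | intermediate
40 | 1α-acetate | C=C1[C@@H]2CC[C@@H]3[C@](C2)(C(=O)OC[C@]32[C@@H](OC(C)=O)CCC(C)(C)[C@H]2C(OC)OC)C1 | intermediate
41 | 15-hydroxy derivative of 40 (hydroxyl toward C14; 15-epimer of 43) | C=C1[C@@H]2CC[C@@H]3[C@](C2)(C(=O)OC[C@]32[C@@H](OC(C)=O)CCC(C)(C)[C@H]2C(OC)OC)[C@H]1O | intermediate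
42 | 15-oxo-16-methylene enone | C=C1[C@@H]2CC[C@@H]3[C@](C2)(C(=O)OC[C@]32[C@@H](OC(C)=O)CCC(C)(C)[C@H]2C(OC)OC)C1=O | intermediate
43 | 15-alcohol with target configuration (6-dimethyl acetal) | C=C1[C@@H]2CC[C@@H]3[C@](C2)(C(=O)OC[C@]32[C@@H](OC(C)=O)CCC(C)(C)[C@H]2C(OC)OC)[C@@H]1O | intermediate
44 | CNP0117386.1 | C=C1[C@@H]2CC[C@@H]3[C@](C2)(C(=O)OC[C@]32[C@@H](OC(C)=O)CCC(C)(C)[C@H]2C=O)[C@@H]1O | target

**Step count:** 24 steps in total. The longest linear sequence is 23 steps (steps 1–10 and 12–24); step 11 prepares the side-chain bromide.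

**Steps most likely to fail**

1. Step 19. The radical cation may lose its silyl group to methanol, or be protonated back to lactone 35, before C15 reaches C8, so that ring D does not close. The fallback sets out from 31 and returns at 38. Double deprotonation of 31 with LiN(i-Pr)2 in THF at −78 °C gives the kinetic enolate at the acetyl methyl group (C15) together with the lactone enolate at C8. Oxidation of this dienolate with Fe(acac)3 (−78 °C → rt) is a known intramolecular oxidative enolate coupling that forms the same C8–C15 bond as a 1,4-dicarbonyl unit; it should give the 16-oxo-17-nor tetracyclic lactone F1. Wittig methylenation of the C16 ketone (Ph3P=CH2, THF) then gives 38.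

2. Step 12. Transfer of the primary alkyl group to C9 may be too slow next to the spiro centre, or may occur from the face syn to the C6 acetal. The fallback sets out from 21 and returns at 31. The smaller, more reactive vinyl group is added instead (CH2=CHMgBr, CuBr·SMe2, Me3SiCl, THF, −78 °C). The silyl ketene acetal is turned into the lithium enolate with MeLi and alkylated with 3-(bromomethyl)but-3-en-2-one to give the 9-vinyl-8-(2-acetylallyl) lactone F2. Ring-closing metathesis with the second-generation Grubbs catalyst, (H2IMes)(PCy3)Cl2Ru=CHPh, in toluene at 80 °C closes ring C at C12=C13 to the cyclohexenyl methyl ketone F3. Hydrogenation (H2, Pd/C, EtOAc) and equilibration with KOt-Bu then give 31.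

3. Step 4. The chiral copper hydride may discriminate the two faces of the enone poorly, because both flanks of C5 are fully substituted. The fallback sets out from 7 and returns at 13. The reduction is run without a chiral ligand ([(Ph3P)CuH]6 cat., Ph2SiH2), and the same aminomethylation, elimination and Luche reduction give racemic 10 F4, racemic 12 F5 and racemic cis alcohol 13 F6. Kinetic resolution by lipase-catalysed acylation (Candida antarctica lipase B, vinyl acetate, t-BuOMe, 30 °C) should acetylate the (1R) enantiomer to the acetate of ent-13 F7, following the usual preference of lipases for secondary alcohols with this arrangement of large and medium groups. The unreacted (1S) alcohol 13 is separated and carried on.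

**Further compounds**

F1 | step 19 | 16-oxo-17-nor tetracyclic lactone (1α-OTBS; 6-dimethyl acetal) | O=C1[C@@H]2CC[C@@H]3[C@](C2)(C(=O)OC[C@]32[C@@H](O[Si](C)(C)C(C)(C)C)CCC(C)(C)[C@H]2C(OC)OC)C1
F2 | step 12 | 9-vinyl-8-(2-acetylprop-2-en-1-yl) lactone (8,9-trans) | C=C[C@@H]1[C@@H](CC(=C)C(C)=O)C(=O)OC[C@]12[C@@H](O[Si](C)(C)C(C)(C)C)CCC(C)(C)[C@H]2C(OC)OC
F3 | step 12 | tricyclic lactone with C12=C13 double bond and 13-acetyl group | CC(=O)C1=CC[C@@H]2[C@@H](C1)C(=O)OC[C@]23[C@@H](O[Si](C)(C)C(C)(C)C)CCC(C)(C)[C@H]3C(OC)OC
F4 | step 4 | racemic 10 (10 with its mirror image; mirror image shown) | CN(C)C[C@H]1C(=O)CCC(C)(C)[C@@H]1C(OC)OC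
F5 | step 4 | racemic 12 (12 with its mirror image; mirror image shown) | C=C1C(=O)CCC(C)(C)[C@@H]1C(OC)OC
F6 | step 4 | racemic 13 (13 with its mirror image; mirror image shown) | C=C1[C@H](O)CCC(C)(C)[C@@H]1C(OC)OC
F7 | step 4 | acetate of the enantiomer of 13 | C=C1[C@H](OC(C)=O)CCC(C)(C)[C@@H]1C(OC)OC
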